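If you distrust a curve, ask it for the one thing it has to deliver: how far this flask gets by the asked time.

common to all: initiator 5 mol%
- Tuesday's: substrate 13 mM; partner 4 equiv; scavenger 0.80 equiv; run made earlier
- Sunday's: substrate 30 mM; partner 4 equiv; scavenger 0.80 equiv; run made earlier
- Monday's: substrate 20 mM; partner 8 equiv; scavenger 0.80 equiv; run made earlier
- flask: substrate 20 mM; partner 4.00 equiv; scavenger 0.800 equiv; time 25 min

- Tuesday's (time / min: substrate / %, product / %): 1.33: 82.5, 16.1; 2.00: 76.8, 21.7; 3.00: 67.0, 29.7; 4.00: 60.9, 35.5; 6.00: 50.9, 44.0; 10.0: 41.2, 52.8; 15.0: 35.4, 58.7
- Sunday's (time / min: substrate / %, product / %): 1.33: 72.2, 25.7; 2.00: 62.9, 35.0; 3.00: 50.6, 46.2; 4.00: 42.8, 55.0; 6.00: 30.3, 66.5; 10.0: 19.7, 76.6; 15.0: 13.3, 82.6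
- Monday's (time / min: substrate / %, product / %): 1.33: 75.0, 23.6; 2.50: 60.1, 37.8; 4.00: 46.6, 51.9; 8.00: 27.8, 70.8; 15.0: 17.7, 80.8

(readings scatter by 0.5 percentage points)

1. part of the substrate that has reacted at 25 min
2. share of the unused partner that is free and not bound as idle adduct, at 25 min

- amounts and yields of released group count idle adduct too
- on the list of suspects stand: initiator -> 2 initiating radical; substrate + initiating radical -> capped initiator + first chain carrier; partner + first chain carrier -> product + second chain carrier; substrate + second chain carrier -> released group + first chain carrier; first chain carrier -> ended carrier; 2 second chain carrier -> ended chains; partner + released group <-> idle adduct; scavenger + released group -> scavenged by-product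
- the earlier runs do not show how much of partner is bound; that part of a forecast is a guess

How do we measure "far"? By the reach: minus the natural logarithm of the fraction of substrate left, which is the pseudo-first-order rate of substrate loss summed over time.

Is Tuesday's reach still growing at its last reading? Yes, but slowly: it stands at 1.04, and its mean rate falls from 0.0529 min⁻¹ to 0.0303 min⁻¹ over the last two intervals. I read that as a decay of 0.123 min⁻¹.

What does it gain by 25 min? Replace the remaining curve by its mean, the rate at the middle of that stretch, and the gain is 0.120.

And the flask, which has Tuesday's equivalents and loading but more substrate? Sunday's reach at 15.0 min is 2.02, so from these two runs, which share their equivalents and loading, I take reach to grow with the substrate charge as a power, the reach exponent 0.794. That lifts Tuesday's reckoned 1.16 at 25 min to 1.63 for the flask, which means 80.4% reacted.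

Isn't the mean a crude step? Integrating the exponential gives a gain of 0.128 and 80.6% reacted.

And the bound partner? The readings do not show it, so I give no figure.

The forecast, built on “a chain whose rate falls as initiator burns out”, says 83%, higher than mine, and offers 90% free as a guess.

The flask gives 80.1% reacted and >99.9% of the unused partner free.

    initiator → 2 initiating radical (k = 0.00370 s⁻¹)
    substrate + initiating radical → capped initiator + first chain carrier (k = 6.00 × 10⁵ M⁻¹ s⁻¹)
    partner + first chain carrier → product + second chain carrier (k = 16000 M⁻¹ s⁻¹)
    substrate + second chain carrier → released group + first chain carrier (k = 9600 M⁻¹ s⁻¹)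
    first chain carrier → ended carrier (k = 77.0 s⁻¹)
    2 second chain carrier → ended chains (k = 2.00 × 10⁷ M⁻¹ s⁻¹)
    partner + released group ⇌ idle adduct, settled at all times (K = 5.60 M⁻¹)
    scavenger + released group → scavenged by-product (k = 35.0 M⁻¹ s⁻¹)

The half-life of initiator by its breakdown alone, 3.1 min, is shorter than the 25 min of the run, and at that time 0.39% of the initiator remains, less than the 20% of the substrate. After 250 min, 80.6% has reacted. The flask's reach is 1.61, and the reach exponent carries it to 0.537 for the neighbour flask with 5.0 mM of substrate, which means 41.6% reacted; that neighbour flask stands at 40.2%.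

(The runs were generated by integration on assumed constants; the scatter is artificial.)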